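## Retrosynthetic overview

1. Each hydroxy-methoxy-quinone ring comes from a 2-alkyl-4,6-dimethoxy-5-methylresorcinol ring by oxidative demethylation. That ring has a local mirror plane, so loss of either methoxy group gives the same quinone.
2. The MOM-protected bis-arene is cut at both aryl–CH2 bonds. This gives a late three-fragment union of two identical aryllithiums with 1,13-diiodotridecane.
3. The arene fragment comes from resorcinol by O-methylation, directed lithiation/C-methylation, dibromination, Br→B→OH exchange and MOM protection.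
4. The C13 linker is assembled as C4 + C5 + C4: two but-3-yn-1-ol units on 1,5-dibromopentane, then hydrogenation and OH→I exchange.
5. No ring is built. Both carbocycles come intact from resorcinol and both become quinone rings together in the last step.

Assumption: the SMILES is read as two identical rings joined by an unbranched (CH2)13 tether (C29H40O8); it has no stereocentre and no stereogenic double bond, so it is achiral and nothing needs stereocontrol; in twofold reactions at equivalent sites only the organolithium species and the half-coupled C–C intermediates are numbered.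

## Fragment A (arene)

Step 1
Reactants: 1 resorcinol
Product: 2 1,3-dimethoxybenzene
Conditions: MeI (2.6 equiv), K2CO3 (3 equiv), acetone, reflux, 16 h
Reagents that add atoms: iodomethane, CI
Why: Williamson ether synthesis, in which both phenoxides formed with K2CO3 are O-methylated by SN2 on MeI.

Step 2
Reactants: 2 1,3-dimethoxybenzene
Product: 4 1,3-dimethoxy-2-methylbenzene, via 2,6-dimethoxyphenyllithium 3 (not isolated)
Conditions: n-BuLi (1.1 equiv), THF, 0 °C to rt, 2 h; MeI (1.3 equiv), 0 °C to rt
Reagents that add atoms: iodomethane, CI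
Why: Directed ortho-metalation, since the C–H between the two coordinating methoxy groups is lithiated selectively and the aryllithium is then methylated by MeI.

Step 3
Reactants: 4 1,3-dimethoxy-2-methylbenzene
Product: 5 1,5-dibromo-2,4-dimethoxy-3-methylbenzene
Conditions: NBS (2.1 equiv), MeCN, 0 °C to rt, dark, 12 h
Reagents that add atoms: N-bromosuccinimide, O=C1CCC(=O)N1Br
Why: Electrophilic aromatic bromination, in which the two equivalent positions ortho to one methoxy group and para to the other react, while ionic conditions spare the benzylic methyl and the C–H meta to both methoxy groups.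

Step 4
Reactants: 5 1,5-dibromo-2,4-dimethoxy-3-methylbenzene
Product: 6 2,2'-(4,6-dimethoxy-5-methyl-1,3-phenylene)bis(4,4,5,5-tetramethyl-1,3,2-dioxaborolane)
Conditions: B2pin2 (2.5 equiv), PdCl2(dppf) (5 mol %), KOAc (6 equiv), 1,4-dioxane, 90 °C, 16 h, Ar
Reagents that add atoms: bis(pinacolato)diboron, CC1(C)OB(OC1(C)C)B1OC(C)(C)C(C)(C)O1
Why: Twofold Miyaura borylation, which works because each C–Br has only one ortho substituent and the weak base KOAc prevents Suzuki homocoupling.

Step 5
Reactants: 6 the bis(pinacol boronate)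
Product: 7 4,6-dimethoxy-5-methylbenzene-1,3-diol
Conditions: 30 % aq. H2O2 (4 equiv), NaOH (2 equiv), THF/H2O, 0 °C, 1 h, Ar; mildly acidic work-up, used at once
Reagents that add atoms: hydrogen peroxide, OO
Why: Boronate oxidation, in which hydroperoxide adds to boron and a 1,2-aryl shift from B to O places an OH exactly where each bromine stood.

Step 6
Reactants: 7 4,6-dimethoxy-5-methylbenzene-1,3-diol
Product: 8 1,5-bis(methoxymethoxy)-2,4-dimethoxy-3-methylbenzene
Conditions: MOMCl (3 equiv), i-Pr2NEt (4 equiv), CH2Cl2, 0 °C to rt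
Reagents that add atoms: chloromethyl methyl ether, COCCl
Why: MOM acetal protection by O-alkylation, which masks the oxidation-prone phenols and puts two strong directing groups on either side of the only remaining ring C–H.

## Fragment B (C13 linker)

Step 7
Reactants: 9 but-3-yn-1-ol
Product: 10 (but-3-yn-1-yloxy)(tert-butyl)dimethylsilane
Conditions: TBSCl (1.1 equiv), Et3N (1.5 equiv), DMAP (5 mol %), CH2Cl2, 0 °C to rt
Reagents that add atoms: tert-butyldimethylsilyl chloride, CC(C)(C)[Si](C)(C)Cl
Why: Silyl ether protection removes the acidic OH, so one equivalent of base later gives a clean acetylide.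

Step 8
Reactants: 10 (but-3-yn-1-yloxy)(tert-butyl)dimethylsilane (2.3 equiv); 11 1,5-dibromopentane (1.0 equiv)
Product: 14 1,13-bis(tert-butyldimethylsilyloxy)trideca-3,10-diyne, via lithium acetylide 12 (not isolated), via bromoalkyne 13 (not isolated)
Conditions: n-BuLi (2.2 equiv), THF, −78 to 0 °C; DMPU, then 11, 0 to 45 °C, 16 h
Reagents that add atoms: none
Why: Twofold SN2 alkylation of a lithium acetylide by an unhindered primary dibromide in a dipolar cosolvent, which joins C4 + C5 + C4 to give the C13 chain.

Step 9
Reactants: 14 1,13-bis(tert-butyldimethylsilyloxy)trideca-3,10-diyne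
Product: 15 1,13-bis(tert-butyldimethylsilyloxy)tridecane
Conditions: H2 (1 atm), 10 % Pd/C, EtOAc, rt
Reagents that add atoms: none
Why: Catalytic hydrogenation saturates both alkynes, and the silyl ethers are stable in the aprotic solvent.

Step 10
Reactants: 15 1,13-bis(tert-butyldimethylsilyloxy)tridecane
Product: 16 tridecane-1,13-diol
Conditions: p-TsOH·H2O (10 mol %), MeOH/CH2Cl2, rt
Reagents that add atoms: none
Why: Acid-catalysed methanolysis cleaves primary TBS ethers quickly, and the diol crystallises.

Step 11
Reactants: 16 tridecane-1,13-diol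
Product: 17 1,13-diiodotridecane
Conditions: I2 (2.5 equiv), PPh3 (2.5 equiv), imidazole (3 equiv), THF/MeCN, 0 °C to rt
Reagents that add atoms: iodine, II
Why: Appel-type (Garegg–Samuelsson) iodination, in which each primary OH is activated as an alkoxyphosphonium ion and displaced by iodide.

## Union and end game

Step 12
Reactants: 8 1,5-bis(methoxymethoxy)-2,4-dimethoxy-3-methylbenzene (2.5 equiv); 17 1,13-diiodotridecane (1.0 equiv)
Product: 20 1,13-bis[2,6-bis(methoxymethoxy)-3,5-dimethoxy-4-methylphenyl]tridecane, via aryllithium 18 (not isolated), via iodotridecyl arene 19 (not isolated)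
Conditions: n-BuLi (2.4 equiv), THF, 0 °C, 1 h; 17, DMPU, 0 °C to rt, 16 h; excess 8 recovered
Reagents that add atoms: none
Why: Directed ortho-metalation at the only ring C–H, flanked by two chelating OMOM groups, followed by twofold SN2 alkylation on the primary diiodide; lithium–iodine exchange is not a problem because the chelated aryllithium is the more stable organolithium.

Step 13
Reactants: 20 the tetra-MOM bis-arene
Product: 21 2,2'-(tridecane-1,13-diyl)bis(4,6-dimethoxy-5-methylbenzene-1,3-diol)
Conditions: conc. HCl (cat.), MeOH/THF, 50 °C, Ar, 3 h; used crude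
Reagents that add atoms: none
Why: Acid-catalysed transacetalisation removes all four aryl MOM groups, and the released formaldehyde acetal cannot attack the fully substituted rings.

Step 14
Reactants: 21 the bis-resorcinol
Product: 22 3,3'-(tridecane-1,13-diyl)bis(2-hydroxy-5-methoxy-6-methylcyclohexa-2,5-diene-1,4-dione) (target)
Conditions: (NH4)2Ce(NO3)6 (4.4 equiv), MeCN/CH2Cl2/H2O, 0 °C, 20 min
Reagents that add atoms: water, O
Why: Oxidative demethylation of a 4-methoxyphenol by two equivalents of tetravalent cerium per ring, in which water adds at a methoxy-bearing carbon and methanol leaves; because of the local mirror plane, attack para or ortho at either methoxy group gives, after tautomerisation, the same 2-hydroxy-5-methoxy-6-methyl-3-alkylquinone.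

## Compound list

1 | resorcinol | Oc1cccc(O)c1 | starting material
2 | 1,3-dimethoxybenzene | COc1cccc(OC)c1 | intermediate
3 | 2,6-dimethoxyphenyllithium | [Li]c1c(OC)cccc1OC | intermediate
4 | 1,3-dimethoxy-2-methylbenzene | COc1cccc(OC)c1C | intermediate
5 | 1,5-dibromo-2,4-dimethoxy-3-methylbenzene | COc1c(C)c(OC)c(Br)cc1Br | intermediate
6 | 2,2'-(4,6-dimethoxy-5-methyl-1,3-phenylene)bis(4,4,5,5-tetramethyl-1,3,2-dioxaborolane) | COc1c(C)c(OC)c(B2OC(C)(C)C(C)(C)O2)cc1B3OC(C)(C)C(C)(C)O3 | intermediate
7 | 4,6-dimethoxy-5-methylbenzene-1,3-diol | COc1c(C)c(OC)c(O)cc1O | intermediate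
8 | 1,5-bis(methoxymethoxy)-2,4-dimethoxy-3-methylbenzene | COCOc1cc(OCOC)c(OC)c(C)c1OC | intermediate
9 | but-3-yn-1-ol | C#CCCO | starting material
10 | (but-3-yn-1-yloxy)(tert-butyl)dimethylsilane | C#CCCO[Si](C)(C)C(C)(C)C | intermediate
11 | 1,5-dibromopentane | BrCCCCCBr | starting material
12 | lithium 4-(tert-butyldimethylsilyloxy)but-1-yn-1-ide | [Li]C#CCCO[Si](C)(C)C(C)(C)C | intermediate
13 | [(9-bromonon-3-yn-1-yl)oxy](tert-butyl)dimethylsilane | BrCCCCCC#CCCO[Si](C)(C)C(C)(C)C | intermediate
14 | 1,13-bis(tert-butyldimethylsilyloxy)trideca-3,10-diyne | CC(C)(C)[Si](C)(C)OCCC#CCCCCCC#CCCO[Si](C)(C)C(C)(C)C | intermediate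
15 | 1,13-bis(tert-butyldimethylsilyloxy)tridecane | CC(C)(C)[Si](C)(C)OCCCCCCCCCCCCCO[Si](C)(C)C(C)(C)C | intermediate
16 | tridecane-1,13-diol | OCCCCCCCCCCCCCO | intermediate
17 | 1,13-diiodotridecane | ICCCCCCCCCCCCCI | intermediate
18 | [2,6-bis(methoxymethoxy)-3,5-dimethoxy-4-methylphenyl]lithium | [Li]c1c(OCOC)c(OC)c(C)c(OC)c1OCOC | intermediate
19 | 2-(13-iodotridecyl)-1,3-bis(methoxymethoxy)-4,6-dimethoxy-5-methylbenzene | ICCCCCCCCCCCCCc1c(OCOC)c(OC)c(C)c(OC)c1OCOC | intermediate
20 | 1,13-bis[2,6-bis(methoxymethoxy)-3,5-dimethoxy-4-methylphenyl]tridecane | COCOc1c(OC)c(C)c(OC)c(OCOC)c1CCCCCCCCCCCCCc1c(OCOC)c(OC)c(C)c(OC)c1OCOC | intermediate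
21 | 2,2'-(tridecane-1,13-diyl)bis(4,6-dimethoxy-5-methylbenzene-1,3-diol) | COc1c(C)c(OC)c(O)c(CCCCCCCCCCCCCc2c(O)c(OC)c(C)c(OC)c2O)c1O | intermediate
22 | 3,3'-(tridecane-1,13-diyl)bis(2-hydroxy-5-methoxy-6-methylcyclohexa-2,5-diene-1,4-dione) | COC1=C(C)C(=O)C(O)=C(CCCCCCCCCCCCCC2=C(O)C(=O)C(C)=C(OC)C2=O)C1=O | target

## Step count

Total step count: 14.
Longest linear sequence: 9 (steps 1–6, then 12–14). The linker branch runs 8 steps (7–11, then 12–14).

## Steps most likely to fail

**Step 12.** The twofold alkylation of a hindered aryllithium may stall at 19 or lose iodide by elimination. The fallback sets out from 8 and 17 and comes back at 20, and it reverses the polarity of the union.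
- Aryllithium 18, made from 8 as before, is quenched with I2 (THF, −78 °C). This gives 2-iodo-1,3-bis(methoxymethoxy)-4,6-dimethoxy-5-methylbenzene F1.
- Zn dust with LiCl (THF, 40 °C) inserts into both C–I bonds of 17. This gives tridecane-1,13-diylbis(zinc iodide) F2.
- A twofold Negishi coupling of F2 with 2.2 equiv of F1 (Pd(OAc)2, RuPhos, THF, 50 °C) delivers 20.

**Step 4.** The twofold borylation of an electron-rich dibromide may suffer protodebromination, and the following oxidation gives an air-sensitive phenol. The fallback sets out from 5 and comes back at 7, bypassing 6 and step 5, and it forms the C–O bonds directly.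
- A twofold palladium-catalysed etherification of 5 with benzyl alcohol ([(allyl)PdCl]2, RockPhos, Cs2CO3, toluene, 90 °C) gives 1,5-bis(benzyloxy)-2,4-dimethoxy-3-methylbenzene F3.
- Hydrogenolysis (H2, 10 % Pd/C, EtOAc/EtOH) releases 7 under neutral, non-oxidising conditions.

**Step 14.** The twofold aqueous one-electron oxidation of a lipophilic tetraphenol may be incomplete or may over-oxidise. The fallback sets out from 21 and comes back at 22, and it separates the oxidation from the C–O cleavage.
- PhI(OAc)2 (2.2 equiv) in dry MeOH at 0 °C, a metal-free two-electron oxidation by trivalent iodine, traps methanol para to the phenol. This gives the isolable 6,6'-(tridecane-1,13-diyl)bis(5-hydroxy-2,4,4-trimethoxy-3-methylcyclohexa-2,5-dien-1-one) F4.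
- F4 is purified and then hydrolysed with aqueous oxalic acid in THF to give 22.

## Further compounds

F1 | step 12 | 2-iodo-1,3-bis(methoxymethoxy)-4,6-dimethoxy-5-methylbenzene | COCOc1c(I)c(OCOC)c(OC)c(C)c1OC
F2 | step 12 | tridecane-1,13-diylbis(zinc iodide) | I[Zn]CCCCCCCCCCCCC[Zn]I
F3 | step 4 | 1,5-bis(benzyloxy)-2,4-dimethoxy-3-methylbenzene | COc1c(C)c(OC)c(OCc2ccccc2)cc1OCc1ccccc1
F4 | step 14 | 6,6'-(tridecane-1,13-diyl)bis(5-hydroxy-2,4,4-trimethoxy-3-methylcyclohexa-2,5-dien-1-one) | COC1=C(C)C(OC)(OC)C(O)=C(CCCCCCCCCCCCCC2=C(O)C(OC)(OC)C(C)=C(OC)C2=O)C1=O
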